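## Retrosynthetic overview

- The plan rests on the six-membered enone ring (C3a–C4–C5–C6–C7–C7a) and its quaternary carbon C3a. If C6 and C7 are excised, a four-membered ketone made of C5, C4, C3a and C7a remains, in which C3a is a prochiral centre flanked by two equivalent ring CH2 groups.
- Last disconnection, lactone bond O1–C7a: the cis-fused γ-lactone comes from the enone acid by bromination of its through-conjugated silyl dienol ether at C7a and closure by the carboxylate.
- Key disconnection, C5–C6 and C7–C7a: enantioselective nickel-catalysed insertion of acetylene into one of the two enantiotopic acyl–CH2 bonds of methyl 2-(1-farnesyl-3-oxocyclobutyl)acetate builds the enone ring and fixes C3a.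
- The cyclobutanone comes from methyl 3,3-dimethoxycyclobutane-1-carboxylate by enolate farnesylation (C3a–C1′), Arndt–Eistert homologation (adds C3) and ketal hydrolysis.
- Ring order: the four-membered ring is bought, the six-membered ring is formed in step 6, the five-membered lactone ring in step 9.

Key step: step 6

Assumption: the sense of induction of the chiral nickel catalyst in step 6 cannot be predicted, so the ligand antipode that gives (S)-12 is taken after a screen; "farnesyl" stands throughout for (2E,6E)-3,7,11-trimethyldodeca-2,6,10-trien-1-yl, and atom labels C2 to C7a are those of the benzofuranone skeleton of the target.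

## Route

Step 1
Reactants: 1 methyl 3,3-dimethoxycyclobutane-1-carboxylate; 2 (2E,6E)-farnesyl bromide
Product: 4 methyl 1-farnesyl-3,3-dimethoxycyclobutane-1-carboxylate, via lithium ester enolate 3 (not isolated)
Conditions: LiN(i-Pr)2 (1.1 equiv), THF, −78 °C; then 2, −78 → 0 °C
Reagents that add atoms: none
Why: Ester enolate alkylation (SN2 at the primary allylic bromide); the ring ester has a single α-hydrogen, so only monoalkylation at the future C3a is possible, and the product is achiral.

Step 2
Reactants: 4 methyl 1-farnesyl-3,3-dimethoxycyclobutane-1-carboxylate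
Product: 5 1-farnesyl-3,3-dimethoxycyclobutane-1-carboxylic acid
Conditions: LiOH·H2O (5 equiv), THF–MeOH–H2O (2:1:1), 60 °C; then 1 M HCl to pH 4, 0 °C
Reagents that add atoms: lithium hydroxide, [Li+].[OH-]
Why: Saponification (acyl–oxygen cleavage by hydroxide); ketal and trisubstituted olefins are inert to base, and the short cold acidification to pH 4 is too mild to open the four-ring ketal.

Step 3
Reactants: 5 1-farnesyl-3,3-dimethoxycyclobutane-1-carboxylic acid
Product: 7 2-diazo-1-(1-farnesyl-3,3-dimethoxycyclobutyl)ethan-1-one, via acid chloride 6 (not isolated)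
Conditions: 1-chloro-N,N,2-trimethylprop-1-en-1-amine (1.2 equiv), CH2Cl2, 0 °C → rt; then CH2N2 (3 equiv), Et2O, 0 °C
Reagents that add atoms: diazomethane, C=[N+]=[N-]
Why: First half of the Arndt–Eistert homologation: the α-chloroenamine makes the acid chloride under neutral conditions (no HCl to touch ketal or polyene), and acylation of diazomethane gives the diazoketone while the excess reagent takes up the HCl.

Step 4
Reactants: 7 2-diazo-1-(1-farnesyl-3,3-dimethoxycyclobutyl)ethan-1-one
Product: 9 methyl 2-(1-farnesyl-3,3-dimethoxycyclobutyl)acetate, via ketene 8 (not isolated)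
Conditions: PhCO2Ag (0.1 equiv), Et3N (3 equiv), MeOH–THF, rt, dark
Reagents that add atoms: methanol, CO
Why: Wolff rearrangement: the quaternary ring carbon migrates readily and methanol traps the ketene, which places a CH2 (the future C3) between C3a and the ester carbon (the future C2); the ketone is still masked, so the diazo chemistry cannot ring-expand it.

Step 5
Reactants: 9 methyl 2-(1-farnesyl-3,3-dimethoxycyclobutyl)acetate
Product: 10 methyl 2-(1-farnesyl-3-oxocyclobutyl)acetate
Conditions: 1 M aq HCl, THF, rt
Reagents that add atoms: water, O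
Why: Acid-catalysed ketal hydrolysis; dilute aqueous acid at room temperature should free the ketone without protonating the trisubstituted olefins or cleaving the methyl ester, and gives the achiral, prochiral 3,3-disubstituted cyclobutanone.

Step 6
Reactants: 10 methyl 2-(1-farnesyl-3-oxocyclobutyl)acetate; 11 acetylene
Product: 12 methyl 2-[(1S)-1-farnesyl-5-oxocyclohex-3-en-1-yl]acetate
Conditions: Ni(cod)2 (10 mol %), TADDOL-derived N,N-dimethylphosphoramidite (20 mol %, antipode per the assumption), toluene, 80 °C, acetylene (5 vol % in N2, 1 atm, slow stream)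
Reagents that add atoms: none
Why: Proposed new method: zerovalent nickel binds the strained carbonyl of 10 together with acetylene and couples them oxidatively to an oxanickelacyclopentene (C5–C6 bond), β-carbon elimination driven by loss of four-ring strain then detaches one of the two ring CH2 groups from C5 to give a seven-membered nickelacycle, and C(sp3)–C(sp2) reductive elimination forms C7–C7a; the nearest known reaction types are the Ni(cod)2/trialkylphosphine-catalysed insertion of internal alkynes into 3,3-disubstituted cyclobutanones and ligand-controlled enantioselective intramolecular C–C activation of prochiral cyclobutanones, but no such insertion has been shown with acetylene gas or, between two separate partners, under asymmetric control. The six-membered enone ring is closed in a formal [4+2] mode, by reductive elimination from the seven-membered nickelacycle, which amounts to a two-carbon expansion of the four-membered ring. C3a, the one new stereocentre, becomes stereogenic when one ring CH2 is detached from C5, and the chiral phosphoramidite on nickel selects that CH2 (the future C7a); the ester carbonyl of the acetate arm can lean on nickel and so should help the catalyst tell this arm from the farnesyl arm. The step needs carbonyl–alkyne coupling to outrun cyclo-oligomerisation of acetylene, which the strained, unhindered, strongly π-accepting cyclobutanone carbonyl and a low stationary acetylene concentration should secure; the alkylnickel intermediate has no β-hydrogen because C3a is fully substituted, and the trisubstituted olefins of the side chain are much poorer ligands for nickel than acetylene.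

Step 7
Reactants: 12 methyl 2-[(1S)-1-farnesyl-5-oxocyclohex-3-en-1-yl]acetate
Product: 13 2-[(1S)-1-farnesyl-5-oxocyclohex-3-en-1-yl]acetic acid
Conditions: LiOH·H2O (2 equiv), THF–H2O (3:1), 0 °C → rt; then 1 M HCl to pH 3
Reagents that add atoms: lithium hydroxide, [Li+].[OH-]
Why: Saponification of an unhindered methyl ester; C3a is quaternary and cannot epimerise, and the enone should tolerate cold aqueous hydroxide.

Step 8
Reactants: 13 2-[(1S)-1-farnesyl-5-oxocyclohex-3-en-1-yl]acetic acid
Product: 15 tert-butyldimethylsilyl 2-[(1R)-5-(tert-butyldimethylsilyloxy)-1-farnesylcyclohexa-2,4-dien-1-yl]acetate, via dipotassium dienolate 14 (not isolated)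
Conditions: KOt-Bu (2.3 equiv), THF, −20 → 0 °C; then TBSCl (3.0 equiv), −78 → 0 °C; non-aqueous work-up (pentane, filtration)
Reagents that add atoms: tert-butyldimethylsilyl chloride, CC(C)(C)[Si](C)(C)Cl
Why: Thermodynamic enolisation and O-silylation: reversible deprotonation by tert-butoxide should funnel the enone into the through-conjugated O–C5=C6–C7=C7a dienolate (loss of a C7a proton, more stable than the cross-conjugated C4 enolate), which silylates on oxygen while the carboxylate becomes the silyl ester, so that the acid is masked and C7a becomes the nucleophilic terminus; C3a is untouched (the descriptor changes only because C7a gains priority).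

Step 9
Reactants: 15 tert-butyldimethylsilyl 2-[(1R)-5-(tert-butyldimethylsilyloxy)-1-farnesylcyclohexa-2,4-dien-1-yl]acetate
Product: 18 (3aR,7aR)-3a-[(2E,6E)-3,7,11-trimethyldodeca-2,6,10-trien-1-yl]-3a,7a-dihydro-1-benzofuran-2,5(3H,4H)-dione, via bromo enone silyl ester 16 (not isolated), via bromo enone carboxylate 17 (not isolated)
Conditions: NBS (1.05 equiv), THF, −78 °C; then AcOH (1.0 equiv), Bu4NF (2.2 equiv), −78 → 0 °C
Reagents that add atoms: none
Why: γ-Bromination of a silyl dienol ether followed by intramolecular SN2 O-alkylation: NBS should attack the electron-rich dienol ether at C7a far faster at −78 °C than the side-chain olefins, fluoride then frees the carboxylate, and its 5-exo-tet displacement of the allylic bromide can close only on the face of C7a that carries the acetate arm, so C7a is set cis to C3 (7aR) under substrate control, the bromide epimers converging through bromide-mediated allylic equilibration.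

## Compound list

1 | methyl 3,3-dimethoxycyclobutane-1-carboxylate | COC(=O)C1CC(OC)(OC)C1 | starting material
2 | (2E,6E)-farnesyl bromide | CC(C)=CCC/C(C)=C/CC/C(C)=C/CBr | starting material
3 | lithium enolate of 1 | [Li+].[O-]C(OC)=C1CC(OC)(OC)C1 | intermediate
4 | methyl 1-farnesyl-3,3-dimethoxycyclobutane-1-carboxylate | CC(C)=CCC/C(C)=C/CC/C(C)=C/CC1(C(=O)OC)CC(OC)(OC)C1 | intermediate
5 | 1-farnesyl-3,3-dimethoxycyclobutane-1-carboxylic acid | CC(C)=CCC/C(C)=C/CC/C(C)=C/CC1(C(=O)O)CC(OC)(OC)C1 | intermediate
6 | 1-farnesyl-3,3-dimethoxycyclobutane-1-carbonyl chloride | CC(C)=CCC/C(C)=C/CC/C(C)=C/CC1(C(=O)Cl)CC(OC)(OC)C1 | intermediate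
7 | 2-diazo-1-(1-farnesyl-3,3-dimethoxycyclobutyl)ethan-1-one | CC(C)=CCC/C(C)=C/CC/C(C)=C/CC1(C(=O)C=[N+]=[N-])CC(OC)(OC)C1 | intermediate
8 | (1-farnesyl-3,3-dimethoxycyclobutyl)ketene | CC(C)=CCC/C(C)=C/CC/C(C)=C/CC1(C=C=O)CC(OC)(OC)C1 | intermediate
9 | methyl 2-(1-farnesyl-3,3-dimethoxycyclobutyl)acetate | CC(C)=CCC/C(C)=C/CC/C(C)=C/CC1(CC(=O)OC)CC(OC)(OC)C1 | intermediate
10 | methyl 2-(1-farnesyl-3-oxocyclobutyl)acetate | CC(C)=CCC/C(C)=C/CC/C(C)=C/CC1(CC(=O)OC)CC(=O)C1 | intermediate
11 | acetylene | C#C | starting material
12 | methyl 2-[(1S)-1-farnesyl-5-oxocyclohex-3-en-1-yl]acetate | CC(C)=CCC/C(C)=C/CC/C(C)=C/C[C@]1(CC(=O)OC)CC(=O)C=CC1 | intermediate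
13 | 2-[(1S)-1-farnesyl-5-oxocyclohex-3-en-1-yl]acetic acid | CC(C)=CCC/C(C)=C/CC/C(C)=C/C[C@]1(CC(=O)O)CC(=O)C=CC1 | intermediate
14 | dipotassium salt of 13 (carboxylate and C5–C7a dienolate) | CC(C)=CCC/C(C)=C/CC/C(C)=C/C[C@]1(CC(=O)[O-])CC([O-])=CC=C1.[K+].[K+] | intermediate
15 | tert-butyldimethylsilyl 2-[(1R)-5-(tert-butyldimethylsilyloxy)-1-farnesylcyclohexa-2,4-dien-1-yl]acetate | CC(C)=CCC/C(C)=C/CC/C(C)=C/C[C@]1(CC(=O)O[Si](C)(C)C(C)(C)C)CC(O[Si](C)(C)C(C)(C)C)=CC=C1 | intermediate
16 | tert-butyldimethylsilyl 2-[(1R)-2-bromo-1-farnesyl-5-oxocyclohex-3-en-1-yl]acetate (both C2 epimers) | CC(C)=CCC/C(C)=C/CC/C(C)=C/C[C@]1(CC(=O)O[Si](C)(C)C(C)(C)C)CC(=O)C=CC1Br | intermediate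
17 | tetrabutylammonium 2-[(1R)-2-bromo-1-farnesyl-5-oxocyclohex-3-en-1-yl]acetate (both C2 epimers) | CC(C)=CCC/C(C)=C/CC/C(C)=C/C[C@]1(CC(=O)[O-])CC(=O)C=CC1Br.CCCC[N+](CCCC)(CCCC)CCCC | intermediate
18 | (3aR,7aR)-3a-[(2E,6E)-3,7,11-trimethyldodeca-2,6,10-trien-1-yl]-3a,7a-dihydro-1-benzofuran-2,5(3H,4H)-dione | CC(C)=CCC/C(C)=C/CC/C(C)=C/C[C@]12CC(=O)C=C[C@H]1OC(=O)C2 | target

## Step count and risks

Total step count: 9. Longest linear sequence: 9 steps (from 1).

**Step 6 (Proposed new method).** Nickel-mediated cyclotrimerisation and polymerisation of acetylene may outrun the carbonyl–alkyne coupling and bury the catalyst. The ligand may also discriminate poorly between the two enantiotopic acyl–CH2 bonds, because both groups on C3a begin with a CH2.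

The fallback uses known chemistry only, sets out from farnesyl bromide 2 and comes back to the route at 12. Birch reduction of commercial 3-methoxybenzoic acid (Li, liquid NH3, THF, t-BuOH, −78 °C; excess metal destroyed with isoprene) gives the dilithium dianion of 3-methoxycyclohexa-2,5-diene-1-carboxylic acid F1. Alkylation at C1 with 2 gives racemic 1-farnesyl-3-methoxycyclohexa-2,5-diene-1-carboxylic acid F2, in which the ring, the quaternary carbon and the oxygen at the future C5 already stand in the 1,3-relationship of the target. Arndt–Eistert homologation under the conditions of steps 3 and 4 leads through 1-farnesyl-3-methoxycyclohexa-2,5-diene-1-carbonyl chloride F3, 2-diazo-1-(1-farnesyl-3-methoxycyclohexa-2,5-dien-1-yl)ethan-1-one F4 and (1-farnesyl-3-methoxycyclohexa-2,5-dien-1-yl)ketene F5 to methyl 2-(1-farnesyl-3-methoxycyclohexa-2,5-dien-1-yl)acetate F6. Dilute aqueous HCl in THF hydrolyses the enol ether, and a little DBU moves the β,γ-olefin into conjugation to give racemic methyl 2-(1-farnesyl-5-oxocyclohex-3-en-1-yl)acetate F7. Preparative chromatography on a chiral stationary phase then delivers the (S)-enantiomer, which is 12, at the cost of half the material.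

**Step 8.** Equilibration may be incomplete, so that enolisation at C4 leads to the cross-conjugated silyl ether. The dienolate may add in a conjugate sense to enone not yet deprotonated, and the silyl ester or dienol ether may hydrolyse on isolation.

The fallback sets out from 13 and comes back at 18 without any silyl intermediate. Equilibration with KOt-Bu in t-BuOH–THF to the dipotassium dienolate 14, then a quench into cold aqueous acetic acid, protonates kinetically at C6 and should give the deconjugated acid 2-[(1R)-1-farnesyl-5-oxocyclohex-2-en-1-yl]acetic acid F8. Pd(OAc)2 (10 mol %), NaOAc, O2 (1 atm) in DMSO then effects a Wacker-type oxidative lactonization. Divalent palladium activates the C7=C7a olefin, the carboxylate adds to C7a on its own face (5-exo), and β-hydride elimination towards C6 restores the enone, which gives 18.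

**Step 9.** The electrophilic bromine may attack the side-chain olefins, or bromolactonisation onto C2′=C3′ may occur once the carboxylate is free. Bromination may take place at C6 in place of C7a, and ring closure at the neopentyl-type C7a may be slow for the epimer that carries bromine on the face of the acetate arm.

The fallback sets out from 15 and comes back at 18. The trivalent iodine oxidant PhI(OAc)2 (1.1 equiv) with BF3·OEt2 in CH2Cl2 at −78 °C is used in place of the halogen. The iodine reagent activates the dienol ether at C7a and the silyl ester oxygen closes the lactone with loss of iodobenzene. The C7a–O bond is thus made without a carbon–bromine bond and without a backside displacement, and no compound outside the list is made on this way (F0).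

Further compounds

F1 | step 6 | dilithium dianion of 3-methoxycyclohexa-2,5-diene-1-carboxylic acid | [Li+].[Li+].[O-]C([O-])=C1C=CCC(OC)=C1
F2 | step 6 | racemic 1-farnesyl-3-methoxycyclohexa-2,5-diene-1-carboxylic acid | CC(C)=CCC/C(C)=C/CC/C(C)=C/CC1(C(=O)O)C=CCC(OC)=C1
F3 | step 6 | racemic 1-farnesyl-3-methoxycyclohexa-2,5-diene-1-carbonyl chloride | CC(C)=CCC/C(C)=C/CC/C(C)=C/CC1(C(=O)Cl)C=CCC(OC)=C1
F4 | step 6 | racemic 2-diazo-1-(1-farnesyl-3-methoxycyclohexa-2,5-dien-1-yl)ethan-1-one | CC(C)=CCC/C(C)=C/CC/C(C)=C/CC1(C(=O)C=[N+]=[N-])C=CCC(OC)=C1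
F5 | step 6 | racemic (1-farnesyl-3-methoxycyclohexa-2,5-dien-1-yl)ketene | CC(C)=CCC/C(C)=C/CC/C(C)=C/CC1(C=C=O)C=CCC(OC)=C1
F6 | step 6 | racemic methyl 2-(1-farnesyl-3-methoxycyclohexa-2,5-dien-1-yl)acetate | CC(C)=CCC/C(C)=C/CC/C(C)=C/CC1(CC(=O)OC)C=CCC(OC)=C1
F7 | step 6 | racemic methyl 2-(1-farnesyl-5-oxocyclohex-3-en-1-yl)acetate | CC(C)=CCC/C(C)=C/CC/C(C)=C/CC1(CC(=O)OC)CC(=O)C=CC1
F8 | step 8 | 2-[(1R)-1-farnesyl-5-oxocyclohex-2-en-1-yl]acetic acid | CC(C)=CCC/C(C)=C/CC/C(C)=C/C[C@]1(CC(=O)O)CC(=O)CC=C1
F0 | step 9 | none | none
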